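**Retrosynthetic overview**

1. Numbering (drimane type): ring A = C1–C5 and C10, ring B = C5–C10; geminal methyls on C4, methyls on C8 and C10, C9=C11H–aryl. The C9=C11 alkene is made last, by adding the lithiated, protected arene to a C9 carbaldehyde and dehydrating. The aldehyde comes from a C9 ketone by one-carbon homologation, and the C8 methyl from thermodynamic enolate methylation.
2. Enabling feature: in ring B the quaternary ring-fusion carbon C10 lies next to C9, the carbon that carries the exocyclic alkene and can therefore stand as a ketone. A C9 carbonyl flanked by quaternary C10 and the C5–C10 fusion bond is the retron of a pinacol 1,2-shift.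
3. Key disconnection: rings A and B are formed together in a thionium-ion-initiated Prins cyclization–pinacol rearrangement of a 1-isopropenylcyclopentyl silyl ether. C1–C2 bond formation closes a transient seven-membered ring; the shift of C5 from C9 to C10 then expands the cyclopentane (C5–C9) to ring B and contracts the seven-membered ring to ring A, with cis ring fusion.
4. The cyclopentanol precursor comes from (1S,4R)-cis-4-acetoxycyclopent-2-en-1-ol: Johnson–Claisen rearrangement (chirality transfer sets C5, builds C4), lactol, Wittig reaction to a vinyl sulfide (latent thionium ion), isopropenyl addition.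
5. Order of ring formation: cyclopentane (chiral pool) → ring A and ring B together (key step) → arene attached last.

Key step: step 8

Remark: compound 1, compound 18, trimethyl orthoisobutyrate and (phenylsulfanylmethyl)triphenylphosphonium chloride are taken as purchasable. Centres that are destroyed later (lactol carbon of 5, sulfide carbon of 12, spiro carbon of 16, C9 of 17, C9 and C11 of 22) and the vinyl sulfide geometry of 6–10 are carried as mixtures and left unspecified in the SMILES.

**Route**

Step 1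
Reactants: 1 (1S,4R)-cis-4-acetoxycyclopent-2-en-1-ol
Product: 3 methyl 2-[(1R,5R)-5-acetoxycyclopent-2-en-1-yl]-2-methylpropanoate, via mixed ketene acetal 2 (not isolated)
Conditions: trimethyl orthoisobutyrate (5 equiv), propionic acid (cat.), xylene, 140 °C, MeOH distilled off
Reagents that add atoms: trimethyl orthoisobutyrate, COC(OC)(OC)C(C)C
Why: Johnson–Claisen rearrangement; the [3,3] shift is suprafacial, so the new C4–C5 bond forms on the ring face of the departing C–O bond (cis to the acetoxy group), which transfers the carbinol configuration to C5 and builds the quaternary C4.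

Step 2
Reactants: 3 methyl 2-[(1R,5R)-5-acetoxycyclopent-2-en-1-yl]-2-methylpropanoate
Product: 4 methyl 2-[(1R,2R)-2-acetoxycyclopentyl]-2-methylpropanoate
Conditions: H2 (1 atm), 10% Pd/C, EtOAc, rt
Reagents that add atoms: none
Why: Heterogeneous catalytic hydrogenation saturates the only C=C bond without touching a stereocentre, so that the ring alkene cannot compete with the isopropenyl group for the thionium ion in step 8.

Step 3
Reactants: 4 methyl 2-[(1R,2R)-2-acetoxycyclopentyl]-2-methylpropanoate
Product: 5 (3aR,6aR)-3,3-dimethylhexahydro-2H-cyclopenta[b]furan-2-ol (lactol epimers)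
Conditions: i-Bu2AlH (3.2 equiv), CH2Cl2, −78 °C; aq. potassium sodium tartrate
Reagents that add atoms: none
Why: Low-temperature partial reduction of an ester with i-Bu2AlH; the acetate is cleaved, the ester stops at the aldehyde level, and the cis hydroxyl closes the five-membered lactol.

Step 4
Reactants: 5 (3aR,6aR)-3,3-dimethylhexahydro-2H-cyclopenta[b]furan-2-ol
Product: 6 (1R,2R)-2-[2-methyl-4-(phenylsulfanyl)but-3-en-2-yl]cyclopentan-1-ol (E/Z mixture)
Conditions: Ph3P(CH2SPh)Cl (2.5 equiv), n-BuLi (2.4 equiv), THF, −78 to 0 °C; then 5, 0 °C to rt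
Reagents that add atoms: (phenylsulfanylmethyl)triphenylphosphonium chloride, [Cl-].c1ccc(cc1)[P+](CSc1ccccc1)(c1ccccc1)c1ccccc1
Why: Wittig olefination of the open hydroxy-aldehyde form of the lactol adds C2 as a vinyl sulfide and frees the C9 hydroxyl; no stereocentre is affected.

Step 5
Reactants: 6 (1R,2R)-2-[2-methyl-4-(phenylsulfanyl)but-3-en-2-yl]cyclopentan-1-ol
Product: 7 (R)-2-[2-methyl-4-(phenylsulfanyl)but-3-en-2-yl]cyclopentan-1-one
Conditions: Dess–Martin periodinane, NaHCO3, CH2Cl2, 0 °C to rt
Reagents that add atoms: none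
Why: Buffered Dess–Martin oxidation is non-basic, so the C5 stereocentre next to the new ketone is not epimerized and the vinyl sulfide is left alone.

Step 6
Reactants: 7 (R)-2-[2-methyl-4-(phenylsulfanyl)but-3-en-2-yl]cyclopentan-1-one
Product: 8 (1R,2R)-2-[2-methyl-4-(phenylsulfanyl)but-3-en-2-yl]-1-(prop-1-en-2-yl)cyclopentan-1-ol
Conditions: isopropenylmagnesium bromide, CeCl3, THF, −78 °C
Reagents that add atoms: isopropenylmagnesium bromide, C=C(C)[Mg]Br
Why: Organocerium 1,2-addition (weakly basic, no enolization); the nucleophile enters anti to the bulky C5 substituent, so the isopropenyl group ends up trans to the side chain.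

Step 7
Reactants: 8 (1R,2R)-2-[2-methyl-4-(phenylsulfanyl)but-3-en-2-yl]-1-(prop-1-en-2-yl)cyclopentan-1-ol
Product: 9 triethyl({(1R,2R)-2-[2-methyl-4-(phenylsulfanyl)but-3-en-2-yl]-1-(prop-1-en-2-yl)cyclopentyl}oxy)silane
Conditions: TESOTf, 2,6-lutidine, CH2Cl2, −78 to 0 °C
Reagents that add atoms: triethylsilyl triflate, CC[Si](CC)(CC)OS(=O)(=O)C(F)(F)F
Why: Silylation of a hindered tertiary alcohol with a silyl triflate; the bulky silyl ether keeps oxygen from trapping the thionium ion irreversibly and later leaves to end the pinacol shift.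

Step 8
Reactants: 9 triethyl({(1R,2R)-2-[2-methyl-4-(phenylsulfanyl)but-3-en-2-yl]-1-(prop-1-en-2-yl)cyclopentyl}oxy)silane
Product: 12 (4aR,8aS)-5,5,8a-trimethyl-7-(phenylsulfanyl)octahydronaphthalen-1(2H)-one (sulfide epimers), via thionium ion 10 (not isolated), via tertiary carbocation 11 (not isolated)
Conditions: TfOH (1.05 equiv), CH2Cl2, −78 to −30 °C; then aq. NaHCO3
Reagents that add atoms: none
Why: Protonation of the vinyl sulfide at C3 gives thionium ion 10, whose C2 is attacked by the terminal carbon C1 of the isopropenyl group (Prins cyclization, 7-endo-trig, closing a transient seven-membered ring C9–C10–C1–C2–C3–C4–C5) to give the tertiary β-silyloxy cation 11 at C10; a pinacol 1,2-shift of C5 from C9 to C10 then expands the cyclopentane to the cyclohexanone (ring B, closed by ring expansion) and at the same time contracts the seven-membered ring to ring A, and loss of the silyl group leaves the C9 ketone. The closest known reaction type is the Prins–pinacol ring-enlarging annulation of 1-alkenylcycloalkanol silyl ethers that carry a tethered acetal or thioacetal, thionium-initiated variants included. C5 migrates with retention onto the face of the C10 cation on which it already sits, and because the isopropenyl group is trans to the side chain the tether can reach C1 from one rotamer only, so the C10 methyl ends up cis to H5 (cis ring fusion); the sulfide-bearing C2 is formed without control and is removed in step 9. The step needs C-protonation of the vinyl sulfide in preference to the 1,1-disubstituted alkene and the silyl ether (secured by the far more basic sulfur-substituted alkene at −78 °C), carbon instead of oxygen capture of the thionium ion (secured by the bulky silyl ether, whose O-participation is reversible), and migration of C5 instead of C8 (secured because only the C5–C9 bond lies in the new ring and is aligned with the empty orbital, its shift turning a seven- into a six-membered ring).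

Step 9
Reactants: 12 (4aR,8aS)-5,5,8a-trimethyl-7-(phenylsulfanyl)octahydronaphthalen-1(2H)-one
Product: 13 (4aR,8aS)-5,5,8a-trimethyloctahydronaphthalen-1(2H)-one
Conditions: Raney nickel (W-2, washed with acetone), EtOH, rt
Reagents that add atoms: none
Why: Raney nickel hydrogenolysis of the C–S bond (reductive desulfurization) removes the C2 substituent and its uncontrolled stereocentre; the hindered ketone should survive the acetone-deactivated catalyst.

Step 10
Reactants: 13 (4aR,8aS)-5,5,8a-trimethyloctahydronaphthalen-1(2H)-one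
Product: 15 (2S,4aR,8aS)-2,5,5,8a-tetramethyloctahydronaphthalen-1(2H)-one, via lithium enolate 14 (not isolated)
Conditions: LiN(iPr)2, THF, −78 °C; MeI, −78 to 0 °C; then NaOMe (cat.), MeOH, rt
Reagents that add atoms: iodomethane, CI
Why: Enolate alkylation is regiospecific because C8 is the only enolizable position (C10 is quaternary); base equilibration then gives the thermodynamic equatorial C8 methyl, cis to the C10 methyl, since the axial epimer would clash 1,3-diaxially with the C1 methylene.

Step 11
Reactants: 15 (2S,4aR,8aS)-2,5,5,8a-tetramethyloctahydronaphthalen-1(2H)-one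
Product: 16 (2S,4aR,8aS)-2,5,5,8a-tetramethyloctahydro-2H-spiro[naphthalene-1,2'-oxirane] (spiro epimers)
Conditions: Me3SI, n-BuLi, THF, −10 °C to rt
Reagents that add atoms: trimethylsulfonium iodide, C[S+](C)C.[I-]
Why: Corey–Chaykovsky epoxidation; the small unstabilized sulfonium ylide can add to the hindered carbonyl, and the configuration of the new spiro centre is lost again in step 12.

Step 12
Reactants: 16 (2S,4aR,8aS)-2,5,5,8a-tetramethyloctahydro-2H-spiro[naphthalene-1,2'-oxirane]
Product: 17 (2S,4aR,8aS)-2,5,5,8a-tetramethyldecahydronaphthalene-1-carbaldehyde (epimers at the aldehyde-bearing carbon)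
Conditions: MgBr2·OEt2, toluene/Et2O, rt
Reagents that add atoms: none
Why: Meinwald rearrangement; the Lewis acid opens the epoxide at the tertiary carbon C9 and a 1,2-hydride shift from C11 gives the homologated aldehyde, whose C9 configuration is irrelevant because C9 becomes sp2.

Step 13
Reactants: 18 2,4,5-trihydroxybenzaldehyde
Product: 19 2,4,5-tris(methoxymethoxy)benzaldehyde
Conditions: NaH, MOMCl, DMF, 0 °C to rt
Reagents that add atoms: chloromethyl methyl ether, COCCl
Why: Williamson-type O-alkylation of the three phenoxides; MOM-oxy groups later direct the metalation.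

Step 14
Reactants: 19 2,4,5-tris(methoxymethoxy)benzaldehyde
Product: 20 2-[2,4,5-tris(methoxymethoxy)phenyl]-1,3-dioxolane
Conditions: 1,2-bis(trimethylsilyloxy)ethane, TMSOTf (cat.), CH2Cl2, −78 °C
Reagents that add atoms: 1,2-bis(trimethylsilyloxy)ethane, C[Si](C)(C)OCCO[Si](C)(C)C
Why: Noyori acetalization under aprotic low-temperature conditions masks the aldehyde against the organolithium of step 15 without cleaving the acid-labile MOM ethers.

Step 15
Reactants: 20 2-[2,4,5-tris(methoxymethoxy)phenyl]-1,3-dioxolane; 17 (2S,4aR,8aS)-2,5,5,8a-tetramethyldecahydronaphthalene-1-carbaldehyde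
Product: 22 [3-(1,3-dioxolan-2-yl)-2,5,6-tris(methoxymethoxy)phenyl][(2S,4aR,8aS)-2,5,5,8a-tetramethyldecahydronaphthalen-1-yl]methanol (epimer mixture), via aryllithium 21 (not isolated)
Conditions: 20, n-BuLi, THF, 0 °C; then 17, −78 to 0 °C; H2O
Reagents that add atoms: none
Why: Directed ortho-metalation at the ring position flanked by two MOM-oxy groups, then 1,2-addition of the aryllithium to the aldehyde, forms the C11–aryl bond; the carbinol configuration is irrelevant.

Step 16
Reactants: 22 [3-(1,3-dioxolan-2-yl)-2,5,6-tris(methoxymethoxy)phenyl][(2S,4aR,8aS)-2,5,5,8a-tetramethyldecahydronaphthalen-1-yl]methanol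
Product: 23 2-[3-{(E)-[(2S,4aR,8aS)-2,5,5,8a-tetramethyloctahydronaphthalen-1(2H)-ylidene]methyl}-2,4,5-tris(methoxymethoxy)phenyl]-1,3-dioxolane
Conditions: Burgess reagent, toluene, 60 °C
Reagents that add atoms: none
Why: Burgess dehydration (syn-elimination of the sulfamate ester); C9–H is the only β-hydrogen, so the alkene can form only between C9 and C11, and the aryl group should turn away from the quaternary C10 to give the E isomer.

Step 17
Reactants: 23 2-[3-{(E)-[(2S,4aR,8aS)-2,5,5,8a-tetramethyloctahydronaphthalen-1(2H)-ylidene]methyl}-2,4,5-tris(methoxymethoxy)phenyl]-1,3-dioxolane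
Product: 24 2,4,5-trihydroxy-3-{(E)-[(2S,4aR,8aS)-2,5,5,8a-tetramethyloctahydronaphthalen-1(2H)-ylidene]methyl}benzaldehyde
Conditions: TMSOTf, 2,2'-bipyridyl, CH2Cl2, 0 °C to rt; then H2O, aq. NaHCO3, under argon
Reagents that add atoms: water, O
Why: Silyl triflate/bipyridyl cleavage of aromatic MOM ethers and of the dioxolane through pyridinium-type intermediates, then hydrolysis; this avoids the strong protic acid that would let a freed ortho-phenol add across the electron-rich alkene.

**Compound list**

1 | (1S,4R)-cis-4-acetoxycyclopent-2-en-1-ol | O[C@@H]1C=C[C@H](OC(C)=O)C1 | starting material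
2 | (1R,4S)-4-[(1-methoxy-2-methylprop-1-en-1-yl)oxy]cyclopent-2-en-1-yl acetate (mixed ketene acetal) | COC(=C(C)C)O[C@@H]1C=C[C@H](OC(C)=O)C1 | intermediate
3 | methyl 2-[(1R,5R)-5-acetoxycyclopent-2-en-1-yl]-2-methylpropanoate | COC(=O)C(C)(C)[C@H]1C=CC[C@H]1OC(C)=O | intermediate
4 | methyl 2-[(1R,2R)-2-acetoxycyclopentyl]-2-methylpropanoate | COC(=O)C(C)(C)[C@H]1CCC[C@H]1OC(C)=O | intermediate
5 | (3aR,6aR)-3,3-dimethylhexahydro-2H-cyclopenta[b]furan-2-ol | CC1(C)C(O)O[C@@H]2CCC[C@H]12 | intermediate
6 | (1R,2R)-2-[2-methyl-4-(phenylsulfanyl)but-3-en-2-yl]cyclopentan-1-ol | O[C@@H]1CCC[C@@H]1C(C)(C)C=CSc1ccccc1 | intermediate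
7 | (R)-2-[2-methyl-4-(phenylsulfanyl)but-3-en-2-yl]cyclopentan-1-one | O=C1CCC[C@@H]1C(C)(C)C=CSc1ccccc1 | intermediate
8 | (1R,2R)-2-[2-methyl-4-(phenylsulfanyl)but-3-en-2-yl]-1-(prop-1-en-2-yl)cyclopentan-1-ol | C=C(C)[C@@]1(O)CCC[C@@H]1C(C)(C)C=CSc1ccccc1 | intermediate
9 | triethyl({(1R,2R)-2-[2-methyl-4-(phenylsulfanyl)but-3-en-2-yl]-1-(prop-1-en-2-yl)cyclopentyl}oxy)silane | C=C(C)[C@@]1(O[Si](CC)(CC)CC)CCC[C@@H]1C(C)(C)C=CSc1ccccc1 | intermediate
10 | phenyl{3-methyl-3-[(1R,2R)-2-(prop-1-en-2-yl)-2-(triethylsilyloxy)cyclopentyl]butylidene}sulfonium (thionium ion) | C=C(C)[C@@]1(O[Si](CC)(CC)CC)CCC[C@@H]1C(C)(C)CC=[S+]c1ccccc1 | intermediate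
11 | (3aS,8aR)-4,8,8-trimethyl-6-(phenylsulfanyl)-3a-(triethylsilyloxy)decahydroazulen-4-ylium | CC[Si](CC)(CC)O[C@]12CCC[C@@H]1C(C)(C)CC(Sc1ccccc1)C[C+]2C | intermediate
12 | (4aR,8aS)-5,5,8a-trimethyl-7-(phenylsulfanyl)octahydronaphthalen-1(2H)-one | O=C1CCC[C@@H]2C(C)(C)CC(Sc3ccccc3)C[C@]12C | intermediate
13 | (4aR,8aS)-5,5,8a-trimethyloctahydronaphthalen-1(2H)-one | O=C1CCC[C@@H]2C(C)(C)CCC[C@]12C | intermediate
14 | lithium (4aR,8aS)-5,5,8a-trimethyl-3,4,4a,5,6,7,8,8a-octahydronaphthalen-1-olate | [Li]OC1=CCC[C@@H]2C(C)(C)CCC[C@]12C | intermediate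
15 | (2S,4aR,8aS)-2,5,5,8a-tetramethyloctahydronaphthalen-1(2H)-one | C[C@H]1CC[C@@H]2C(C)(C)CCC[C@]2(C)C1=O | intermediate
16 | (2S,4aR,8aS)-2,5,5,8a-tetramethyloctahydro-2H-spiro[naphthalene-1,2'-oxirane] | C[C@H]1CC[C@@H]2C(C)(C)CCC[C@]2(C)C13CO3 | intermediate
17 | (2S,4aR,8aS)-2,5,5,8a-tetramethyldecahydronaphthalene-1-carbaldehyde | C[C@H]1CC[C@@H]2C(C)(C)CCC[C@]2(C)C1C=O | intermediate
18 | 2,4,5-trihydroxybenzaldehyde | O=Cc1cc(O)c(O)cc1O | starting material
19 | 2,4,5-tris(methoxymethoxy)benzaldehyde | COCOc1cc(OCOC)c(OCOC)cc1C=O | intermediate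
20 | 2-[2,4,5-tris(methoxymethoxy)phenyl]-1,3-dioxolane | COCOc1cc(OCOC)c(OCOC)cc1C1OCCO1 | intermediate
21 | [3-(1,3-dioxolan-2-yl)-2,5,6-tris(methoxymethoxy)phenyl]lithium | [Li]c1c(OCOC)c(OCOC)cc(C2OCCO2)c1OCOC | intermediate
22 | [3-(1,3-dioxolan-2-yl)-2,5,6-tris(methoxymethoxy)phenyl][(2S,4aR,8aS)-2,5,5,8a-tetramethyldecahydronaphthalen-1-yl]methanol | C[C@H]1CC[C@@H]2C(C)(C)CCC[C@]2(C)C1C(O)c3c(OCOC)c(OCOC)cc(C4OCCO4)c3OCOC | intermediate
23 | 2-[3-{(E)-[(2S,4aR,8aS)-2,5,5,8a-tetramethyloctahydronaphthalen-1(2H)-ylidene]methyl}-2,4,5-tris(methoxymethoxy)phenyl]-1,3-dioxolane | C[C@H]1CC[C@@H]2C(C)(C)CCC[C@]2(C)/C1=C/c3c(OCOC)c(OCOC)cc(C4OCCO4)c3OCOC | intermediate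
24 | 2,4,5-trihydroxy-3-{(E)-[(2S,4aR,8aS)-2,5,5,8a-tetramethyloctahydronaphthalen-1(2H)-ylidene]methyl}benzaldehyde | C[C@H]1CC[C@@H]2C(C)(C)CCC[C@]2(C)/C1=C/c1c(O)c(O)cc(C=O)c1O | target

**Step count and risks**

Total step count: 17. Longest linear sequence: 15 steps (steps 1–12 and 15–17).

Steps most likely to fail:

Step 8. The seven-membered Prins closure may be outrun by ionization of the tertiary allylic silyl ether, by capture of the thionium ion at oxygen, or by proton loss from the C10 cation before the 1,2-shift. The fallback separates ring closure from ring expansion and sets out from 9. The vinyl sulfide is hydrolysed (HgCl2, CaCO3, wet MeCN) to 3-methyl-3-[(1R,2R)-2-(prop-1-en-2-yl)-2-(triethylsilyloxy)cyclopentyl]butanal F1. A Me2AlCl-promoted intramolecular carbonyl-ene reaction of type 2 (aldehyde tethered to the central carbon of the ene unit, a mode that closes seven-membered rings well) should give (3aR,8aR)-8,8-dimethyl-4-methylidene-3a-(triethylsilyloxy)decahydroazulen-6-ol F2. Protonation of the exocyclic methylene (BF3·OEt2 with a trace of water, or TsOH) regenerates the C10 cation and triggers the same pinacol shift, still expanding the cyclopentane to ring B, to give (4aR,8aS)-7-hydroxy-5,5,8a-trimethyloctahydronaphthalen-1(2H)-one F3. The extra hydroxyl is removed by Barton–McCombie deoxygenation through O-[(4aR,8aS)-4,4,8a-trimethyl-8-oxodecahydronaphthalen-2-yl] 1H-imidazole-1-carbothioate F4 (1,1'-thiocarbonyldiimidazole, then Bu3SnH, AIBN), which comes back to the route at 13.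

Step 12. Epoxide opening at the crowded tertiary centre may be followed by proton loss to an allylic alcohol or by a 1,2-alkyl shift with ring enlargement instead of the hydride shift. The fallback sets out from 15 and bypasses the epoxide: reductive cyanation with TosMIC (t-BuOK, DME, EtOH) should give (2S,4aR,8aS)-2,5,5,8a-tetramethyldecahydronaphthalene-1-carbonitrile F5, and i-Bu2AlH (toluene, −78 °C, then dilute HCl) reduces the nitrile to the aldehyde, coming back at 17.

Step 17. A freed ortho-phenol may add across the electron-rich alkene under the Lewis-acidic conditions, or the hydroxyquinol may oxidize in air while three MOM ethers are cleaved slowly. The fallback changes the protecting group to one that leaves under basic fluoride conditions and sets out from 18. SEMCl and NaH give 2,4,5-tris{[2-(trimethylsilyl)ethoxy]methoxy}benzaldehyde F6. Acetalization as in step 14 gives 2-(2,4,5-tris{[2-(trimethylsilyl)ethoxy]methoxy}phenyl)-1,3-dioxolane F7. Lithiation and addition to 17 as in step 15 give the SEM-protected carbinol F8, and Burgess dehydration gives the SEM-protected alkene F9. Bu4NF in DMPU at 60 °C under argon cleaves the three SEM ethers by fluoride-induced fragmentation to 3-{(E)-[(2S,4aR,8aS)-2,5,5,8a-tetramethyloctahydronaphthalen-1(2H)-ylidene]methyl}-4-(1,3-dioxolan-2-yl)benzene-1,2,5-triol F10. Brief treatment with wet silica gel and oxalic acid releases the aldehyde and comes back at 24.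

Further compounds
F1 | step 8 | 3-methyl-3-[(1R,2R)-2-(prop-1-en-2-yl)-2-(triethylsilyloxy)cyclopentyl]butanal | C=C(C)[C@@]1(O[Si](CC)(CC)CC)CCC[C@@H]1C(C)(C)CC=O
F2 | step 8 | (3aR,8aR)-8,8-dimethyl-4-methylidene-3a-(triethylsilyloxy)decahydroazulen-6-ol | C=C1CC(O)CC(C)(C)[C@H]2CCC[C@]12O[Si](CC)(CC)CC
F3 | step 8 | (4aR,8aS)-7-hydroxy-5,5,8a-trimethyloctahydronaphthalen-1(2H)-one | O=C1CCC[C@@H]2C(C)(C)CC(O)C[C@]12C
F4 | step 8 | O-[(4aR,8aS)-4,4,8a-trimethyl-8-oxodecahydronaphthalen-2-yl] 1H-imidazole-1-carbothioate | O=C1CCC[C@@H]2C(C)(C)CC(OC(=S)n3ccnc3)C[C@]12C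
F5 | step 12 | (2S,4aR,8aS)-2,5,5,8a-tetramethyldecahydronaphthalene-1-carbonitrile | C[C@H]1CC[C@@H]2C(C)(C)CCC[C@]2(C)C1C#N
F6 | step 17 | 2,4,5-tris{[2-(trimethylsilyl)ethoxy]methoxy}benzaldehyde | O=Cc1cc(OCOCC[Si](C)(C)C)c(OCOCC[Si](C)(C)C)cc1OCOCC[Si](C)(C)C
F7 | step 17 | 2-(2,4,5-tris{[2-(trimethylsilyl)ethoxy]methoxy}phenyl)-1,3-dioxolane | C[Si](C)(C)CCOCOc1cc(OCOCC[Si](C)(C)C)c(OCOCC[Si](C)(C)C)cc1C1OCCO1
F8 | step 17 | [3-(1,3-dioxolan-2-yl)-2,5,6-tris{[2-(trimethylsilyl)ethoxy]methoxy}phenyl][(2S,4aR,8aS)-2,5,5,8a-tetramethyldecahydronaphthalen-1-yl]methanol | C[C@H]1CC[C@@H]2C(C)(C)CCC[C@]2(C)C1C(O)c3c(OCOCC[Si](C)(C)C)c(OCOCC[Si](C)(C)C)cc(C4OCCO4)c3OCOCC[Si](C)(C)C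
F9 | step 17 | 2-[3-{(E)-[(2S,4aR,8aS)-2,5,5,8a-tetramethyloctahydronaphthalen-1(2H)-ylidene]methyl}-2,4,5-tris{[2-(trimethylsilyl)ethoxy]methoxy}phenyl]-1,3-dioxolane | C[C@H]1CC[C@@H]2C(C)(C)CCC[C@]2(C)/C1=C/c3c(OCOCC[Si](C)(C)C)c(OCOCC[Si](C)(C)C)cc(C4OCCO4)c3OCOCC[Si](C)(C)C
F10 | step 17 | 3-{(E)-[(2S,4aR,8aS)-2,5,5,8a-tetramethyloctahydronaphthalen-1(2H)-ylidene]methyl}-4-(1,3-dioxolan-2-yl)benzene-1,2,5-triol | C[C@H]1CC[C@@H]2C(C)(C)CCC[C@]2(C)/C1=C/c3c(O)c(O)cc(C4OCCO4)c3O
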